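**Retrosynthetic overview**

- The plan rests on ring A: a benzene with no ring hydrogen, oxygen at C2, C4 and C6 and carbon at C1 (CH2 bridge to C3 of pyrone ring B), C3 (prenyl) and C5 (acyl). Electrophilic substitution cannot place this pattern selectively, so ring A is built from acyclic carbons.
- Last disconnections: the three O–MOM bonds, then the C5–acyl bond (iodine–magnesium exchange at C5, addition to (R)-2-methylbutanal, oxidation).
- Key disconnection: the C2–C3, C4–C5 and C1–C2 bonds of ring A, which leads back to a 3-methoxy-4-(pyronylmethyl)cyclobutenone and a prenyl-bearing siloxyalkyne (vinylketene/ynol ether benzannulation).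
- The cyclobutenone comes from a ring B propanoic acid (as its ketene) and methoxyethyne; the acid comes from the ring B pyrone and benzyl acrylate; the pyrone comes from the dianion of methyl 3-oxopentanoate. The siloxyalkyne comes from prenyl bromide.
- Ring order: ring B first (step 2), ring A last (step 10).

Key step: step 10

Assumption: ring A is numbered from the carbon bearing the CH2 bridge (C1) round to the carbon bearing OMe (C6); (R)-2-methylbutanoic acid of high enantiomeric purity is taken as purchasable, while methoxyethyne is not and is made in step 6 so that the cyclobutenone forms with its side chain unambiguously at C4.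

**Step 1**
Reactants: 1 methyl 3-oxopentanoate; 2 N-methoxy-N-methylpropanamide
Product: 4 methyl 4-methyl-3,5-dioxoheptanoate (racemic), via dilithium dianion 3 (not isolated)
Conditions: LiN(i-Pr)2 (2.2 equiv), THF, 0 °C; then 2, −78 → 0 °C; aq. HCl
Reagents that add atoms: none
Why: Acylation of a β-keto ester dianion at its more reactive γ-carbon; the chelated N-methoxy-N-methylamide adduct should collapse only on work-up, so the more acidic tricarbonyl product cannot quench unreacted dianion.

**Step 2**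
Reactants: 4 methyl 4-methyl-3,5-dioxoheptanoate
Product: 5 6-ethyl-4-hydroxy-5-methyl-2H-pyran-2-one (ring B)
Conditions: DBU (1.5 equiv), toluene, 100 °C; then aq. HCl
Reagents that add atoms: none
Why: Enol lactonisation of a 3,5-dioxo ester: the oxygen of the C5 enolate closes on the ester with loss of methanol, the standard route to 4-hydroxy-2-pyrones.

**Step 3**
Reactants: 5 6-ethyl-4-hydroxy-5-methyl-2H-pyran-2-one; 6 benzyl prop-2-enoate (benzyl acrylate)
Product: 7 benzyl 3-(6-ethyl-4-hydroxy-5-methyl-2-oxo-2H-pyran-3-yl)propanoate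
Conditions: DBU (0.2 equiv), MeCN, 60 °C
Reagents that add atoms: none
Why: Michael addition of a cyclic vinylogous acid: C3 is the only free nucleophilic carbon of the pyronate (C5 is blocked), O-addition is reversible, and protonation of the ester enolate by the acidic substrate should make C-alkylation the thermodynamic outcome.

**Step 4**
Reactants: 7 benzyl 3-(6-ethyl-4-hydroxy-5-methyl-2-oxo-2H-pyran-3-yl)propanoate
Product: 8 benzyl 3-[6-ethyl-4-(methoxymethoxy)-5-methyl-2-oxo-2H-pyran-3-yl]propanoate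
Conditions: MOMCl, i-Pr2NEt, CH2Cl2, 0 °C → rt
Reagents that add atoms: chloromethyl methyl ether, COCCl
Why: Williamson-type O-alkylation of the vinylogous acid by a hard electrophile at the C4 oxygen masks the acidic OH, which would otherwise protonate the ketene and the siloxyalkyne later on.

**Step 5**
Reactants: 8 benzyl 3-[6-ethyl-4-(methoxymethoxy)-5-methyl-2-oxo-2H-pyran-3-yl]propanoate
Product: 9 3-[6-ethyl-4-(methoxymethoxy)-5-methyl-2-oxo-2H-pyran-3-yl]propanoic acid
Conditions: H2 (1 atm), Pd/C (10%), EtOAc, rt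
Reagents that add atoms: none
Why: Hydrogenolysis of the benzyl ester is neutral, so the acid-labile MOM ether and the base-sensitive lactone should survive, and the tetrasubstituted pyrone double bonds are not reduced at this pressure.

**Step 6**
Reactants: 10 2-chloro-1,1-dimethoxyethane
Product: 12 methoxyethyne (kept as a cold CH2Cl2 solution), via sodium methoxyethynide 11 (not isolated)
Conditions: NaNH2 (3.2 equiv), liq. NH3, −33 °C; NH3 removed; satd aq. NaCl, −70 °C → rt, distilled into CH2Cl2 at −78 °C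
Reagents that add atoms: none
Why: Twofold base-induced elimination from the α-chloro acetal (loss of HCl, then of methanol) gives the sodium alkynide, which is protonated on aqueous quench; this is the standard preparation of alkoxyacetylenes.

**Step 7**
Reactants: 9 3-[6-ethyl-4-(methoxymethoxy)-5-methyl-2-oxo-2H-pyran-3-yl]propanoic acid; 12 methoxyethyne
Product: 15 4-{[6-ethyl-4-(methoxymethoxy)-5-methyl-2-oxo-2H-pyran-3-yl]methyl}-3-methoxycyclobut-2-en-1-one (racemic), via acid chloride 13 (not isolated), via ketene 14 (not isolated)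
Conditions: 1-chloro-N,N,2-trimethylprop-1-en-1-amine, CH2Cl2, 0 °C; then added slowly to 12 (4 equiv), Et3N, CH2Cl2, 0 °C → rt, sealed flask
Reagents that add atoms: none
Why: The chloroenamine makes the acid chloride without HCl (the MOM ether is kept), Et3N dehydrochlorinates it to the aldoketene, and [2+2] cycloaddition with the alkoxyalkyne joins the unsubstituted alkyne carbon to the ketene carbonyl carbon, so the side chain sits at C4 and the methoxy group at C3 with no regiochemical ambiguity.

**Step 8**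
Reactants: 16 1-bromo-3-methylbut-2-ene (prenyl bromide); 17 ethynylmagnesium bromide
Product: 18 5-methylhex-4-en-1-yne
Conditions: 17 (1.5 equiv), CuCl (5 mol%), THF, 0 → 40 °C; fractional distillation
Reagents that add atoms: none
Why: CuCl-catalysed coupling of an alkynyl Grignard reagent with an allylic bromide; the alkynylcopper species should attack the unhindered primary terminus (SN2) and give the skipped enyne.

**Step 9**
Reactants: 18 5-methylhex-4-en-1-yne
Product: 21 triisopropyl[(5-methylhex-4-en-1-yn-1-yl)oxy]silane, via lithium acetylide 19 (not isolated), via lithium ynolate 20 (not isolated)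
Conditions: n-BuLi, THF, −78 °C; t-BuOOLi (from t-BuOOH and LiN(SiMe3)2), −78 → 0 °C; then TIPSOTf, −78 → 0 °C
Reagents that add atoms: tert-butyl hydroperoxide, CC(C)(C)OO; triisopropylsilyl trifluoromethanesulfonate, CC(C)[Si](OS(=O)(=O)C(F)(F)F)(C(C)C)C(C)C
Why: The lithium acetylide attacks the peroxide oxygen of lithium tert-butyl peroxide and expels tert-butoxide (acetylide-to-ynolate oxidation), and the ynolate is O-silylated by the bulky silyl triflate, the usual route from terminal alkynes to siloxyalkynes.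

**Step 10**
Reactants: 15 4-{[6-ethyl-4-(methoxymethoxy)-5-methyl-2-oxo-2H-pyran-3-yl]methyl}-3-methoxycyclobut-2-en-1-one; 21 triisopropyl[(5-methylhex-4-en-1-yn-1-yl)oxy]silane
Product: 26 6-ethyl-3-{[2-hydroxy-6-methoxy-3-(3-methylbut-2-en-1-yl)-4-(triisopropylsilyloxy)phenyl]methyl}-4-(methoxymethoxy)-5-methyl-2H-pyran-2-one, via vinylketene 22 (not isolated), via alkenylcyclobutenone 23 (not isolated), via dienylketene 24 (not isolated), via cyclohexadienone 25 (not isolated)
Conditions: 21 (1.8 equiv), degassed toluene (0.3 M), 80 °C then 110 °C, sealed tube, argon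
Reagents that add atoms: none
Why: Thermal four-electron electrocyclic opening of 15 gives vinylketene 22 (side chain turning outward), the siloxyalkyne adds across the ketene C=C in a [2+2] cycloaddition with its prenyl-bearing carbon bonding to the ketene carbonyl carbon (23), a second four-electron opening gives dienylketene 24, and six-electron electrocyclisation to 25 followed by tautomerisation should deliver phenol 26. This is the Danheiser benzannulation of cyclobutenones with siloxyalkynes, applied here to the less common 3-alkoxy-substituted vinylketene. Ring A is closed by the thermally allowed disrotatory six-electron electrocyclisation that joins the former ketene carbon (C2) to the former C4 of the cyclobutenone (C1), after the cycloaddition has made the C2–C3 and C4–C5 bonds. No stereocentre is formed, since the racemic centre of 15 becomes an sp2 ring carbon. The step needs one regiochemistry in the [2+2] addition, and this is fixed by the polarisation of the siloxyalkyne (carbon remote from oxygen nucleophilic) and of the ketene (carbonyl carbon electrophilic), which places OH at C2, prenyl at C3, silyloxy at C4, H at C5, OMe at C6 and the bridge at C1. It also needs ring B to stay out of the reaction, which its full substitution and electron-rich 4-alkoxy character should secure against an electron-rich alkyne, while the excess of alkyne keeps the slower methoxy-substituted vinylketene from dimerising or acylating the product.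

**Step 11**
Reactants: 26 6-ethyl-3-{[2-hydroxy-6-methoxy-3-(3-methylbut-2-en-1-yl)-4-(triisopropylsilyloxy)phenyl]methyl}-4-(methoxymethoxy)-5-methyl-2H-pyran-2-one
Product: 27 3-{[2,4-dihydroxy-6-methoxy-3-(3-methylbut-2-en-1-yl)phenyl]methyl}-6-ethyl-4-(methoxymethoxy)-5-methyl-2H-pyran-2-one
Conditions: Bu4NF, AcOH, THF, 0 °C
Reagents that add atoms: none
Why: Fluoride cleavage of the aryl silyl ether is driven by Si–F bond formation; the acetic acid buffer protects the electron-rich bis-phenol and leaves the MOM ether and lactone untouched.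

**Step 12**
Reactants: 27 3-{[2,4-dihydroxy-6-methoxy-3-(3-methylbut-2-en-1-yl)phenyl]methyl}-6-ethyl-4-(methoxymethoxy)-5-methyl-2H-pyran-2-one
Product: 28 6-ethyl-3-{[6-methoxy-2,4-bis(methoxymethoxy)-3-(3-methylbut-2-en-1-yl)phenyl]methyl}-4-(methoxymethoxy)-5-methyl-2H-pyran-2-one
Conditions: MOMCl (4 equiv), i-Pr2NEt, Bu4NI (cat.), CH2Cl2, 0 → 40 °C
Reagents that add atoms: chloromethyl methyl ether, COCCl
Why: Williamson-type etherification of both phenols puts the same acid-labile group on all three acidic oxygens, so one final step can free them, and the MOM-oxy group at C4 will assist metalation at C5.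

**Step 13**
Reactants: 28 6-ethyl-3-{[6-methoxy-2,4-bis(methoxymethoxy)-3-(3-methylbut-2-en-1-yl)phenyl]methyl}-4-(methoxymethoxy)-5-methyl-2H-pyran-2-one
Product: 29 6-ethyl-3-{[5-iodo-6-methoxy-2,4-bis(methoxymethoxy)-3-(3-methylbut-2-en-1-yl)phenyl]methyl}-4-(methoxymethoxy)-5-methyl-2H-pyran-2-one
Conditions: NIS (1.05 equiv), MeCN, 0 °C → rt, dark
Reagents that add atoms: N-iodosuccinimide, O=C1CCC(=O)N1I
Why: Electrophilic aromatic iodination at C5, the only open position of a 1,3,5-trioxygenated benzene, should be far faster than attack of NIS on the trisubstituted alkene when no acid or internal nucleophile is present.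

**Step 14**
Reactants: 30 (2R)-2-methylbutanoic acid
Product: 31 (2R)-2-methylbutan-1-ol
Conditions: LiAlH4, Et2O, 0 °C → rt; Na2SO4·10H2O quench
Reagents that add atoms: none
Why: Hydride reduction of the carboxylic acid; the carboxylate is not enolised under these conditions, so the α-stereocentre is carried through unchanged.

**Step 15**
Reactants: 31 (2R)-2-methylbutan-1-ol
Product: 32 (2R)-2-methylbutanal
Conditions: TEMPO (1 mol%), KBr (10 mol%), NaOCl, NaHCO3, CH2Cl2/H2O, 0 °C; distilled and used at once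
Reagents that add atoms: none
Why: Oxoammonium-mediated (Anelli) oxidation stops at the aldehyde under near-neutral two-phase conditions, which are established for 2-methylbutan-1-ol without loss of configuration if the aldehyde is kept cold and used directly.

**Step 16**
Reactants: 29 6-ethyl-3-{[5-iodo-6-methoxy-2,4-bis(methoxymethoxy)-3-(3-methylbut-2-en-1-yl)phenyl]methyl}-4-(methoxymethoxy)-5-methyl-2H-pyran-2-one; 32 (2R)-2-methylbutanal
Product: 34 6-ethyl-3-{[5-[(2R)-1-hydroxy-2-methylbutyl]-6-methoxy-2,4-bis(methoxymethoxy)-3-(3-methylbut-2-en-1-yl)phenyl]methyl}-4-(methoxymethoxy)-5-methyl-2H-pyran-2-one (mixture of carbinol epimers), via arylmagnesium chloride 33 (not isolated)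
Conditions: i-PrMgCl·LiCl, THF, −20 °C; then 32 (2 equiv), −40 → 0 °C; aq. NH4Cl
Reagents that add atoms: none
Why: Iodine–magnesium exchange, helped by the flanking MOM-oxy and methoxy groups, gives an aryl Grignard reagent that should be too weak a base and nucleophile to attack the vinylogous-carbonate pyrone at low temperature but adds to the aldehyde; the carbinol centre forms as a mixture that step 17 removes, and the α-centre comes unchanged from 32.

**Step 17**
Reactants: 34 6-ethyl-3-{[5-[(2R)-1-hydroxy-2-methylbutyl]-6-methoxy-2,4-bis(methoxymethoxy)-3-(3-methylbut-2-en-1-yl)phenyl]methyl}-4-(methoxymethoxy)-5-methyl-2H-pyran-2-one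
Product: 35 6-ethyl-3-{[6-methoxy-2,4-bis(methoxymethoxy)-5-[(2R)-2-methylbutanoyl]-3-(3-methylbut-2-en-1-yl)phenyl]methyl}-4-(methoxymethoxy)-5-methyl-2H-pyran-2-one
Conditions: Dess–Martin periodinane, NaHCO3, CH2Cl2, 0 °C → rt
Reagents that add atoms: none
Why: Dess–Martin oxidation under buffered, non-enolising conditions should convert both carbinol epimers into one ketone and leave the α-stereocentre, the prenyl group and the MOM ethers intact.

**Step 18**
Reactants: 35 6-ethyl-3-{[6-methoxy-2,4-bis(methoxymethoxy)-5-[(2R)-2-methylbutanoyl]-3-(3-methylbut-2-en-1-yl)phenyl]methyl}-4-(methoxymethoxy)-5-methyl-2H-pyran-2-one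
Product: 36 3-{[2,4-dihydroxy-6-methoxy-5-[(2R)-2-methylbutanoyl]-3-(3-methylbut-2-en-1-yl)phenyl]methyl}-6-ethyl-4-hydroxy-5-methyl-2H-pyran-2-one (target, CNP0233274.1)
Conditions: 3 M aq. HCl/MeOH (1:5), rt
Reagents that add atoms: none
Why: Acid-catalysed acetal exchange with methanol cleaves the three MOM ethers; the mild conditions should avoid enolisation of the hindered aryl ketone (so the (R) centre is kept) and cyclisation of the prenyl group onto the neighbouring phenols.

**Compound list**

1 | methyl 3-oxopentanoate | CCC(=O)CC(=O)OC | starting material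
2 | N-methoxy-N-methylpropanamide | CCC(=O)N(C)OC | starting material
3 | dilithium dianion of methyl 3-oxopentanoate | C[CH-]C(=O)[CH-]C(=O)OC.[Li+].[Li+] | intermediate
4 | methyl 4-methyl-3,5-dioxoheptanoate (racemic) | CCC(=O)C(C)C(=O)CC(=O)OC | intermediate
5 | 6-ethyl-4-hydroxy-5-methyl-2H-pyran-2-one | CCc1oc(=O)cc(O)c1C | intermediate
6 | benzyl prop-2-enoate | C=CC(=O)OCc1ccccc1 | starting material
7 | benzyl 3-(6-ethyl-4-hydroxy-5-methyl-2-oxo-2H-pyran-3-yl)propanoate | CCc1oc(=O)c(CCC(=O)OCc2ccccc2)c(O)c1C | intermediate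
8 | benzyl 3-[6-ethyl-4-(methoxymethoxy)-5-methyl-2-oxo-2H-pyran-3-yl]propanoate | CCc1oc(=O)c(CCC(=O)OCc2ccccc2)c(OCOC)c1C | intermediate
9 | 3-[6-ethyl-4-(methoxymethoxy)-5-methyl-2-oxo-2H-pyran-3-yl]propanoic acid | CCc1oc(=O)c(CCC(=O)O)c(OCOC)c1C | intermediate
10 | 2-chloro-1,1-dimethoxyethane | COC(CCl)OC | starting material
11 | sodium methoxyethynide | COC#[C-].[Na+] | intermediate
12 | methoxyethyne | COC#C | intermediate
13 | 3-[6-ethyl-4-(methoxymethoxy)-5-methyl-2-oxo-2H-pyran-3-yl]propanoyl chloride | CCc1oc(=O)c(CCC(Cl)=O)c(OCOC)c1C | intermediate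
14 | 3-[6-ethyl-4-(methoxymethoxy)-5-methyl-2-oxo-2H-pyran-3-yl]prop-1-en-1-one (ketene) | CCc1oc(=O)c(CC=C=O)c(OCOC)c1C | intermediate
15 | 4-{[6-ethyl-4-(methoxymethoxy)-5-methyl-2-oxo-2H-pyran-3-yl]methyl}-3-methoxycyclobut-2-en-1-one (racemic) | O=C1C=C(OC)C1Cc1c(OCOC)c(C)c(CC)oc1=O | intermediate
16 | 1-bromo-3-methylbut-2-ene | CC(C)=CCBr | starting material
17 | ethynylmagnesium bromide | C#C[Mg]Br | starting material
18 | 5-methylhex-4-en-1-yne | CC(C)=CCC#C | intermediate
19 | lithium 5-methylhex-4-en-1-yn-1-ide | CC(C)=CCC#[C-].[Li+] | intermediate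
20 | lithium 5-methylhex-4-en-1-yn-1-olate | CC(C)=CCC#C[O-].[Li+] | intermediate
21 | triisopropyl[(5-methylhex-4-en-1-yn-1-yl)oxy]silane | CC(C)=CCC#CO[Si](C(C)C)(C(C)C)C(C)C | intermediate
22 | (3Z)-3-methoxy-5-[6-ethyl-4-(methoxymethoxy)-5-methyl-2-oxo-2H-pyran-3-yl]penta-1,3-dien-1-one (vinylketene) | O=C=C/C(OC)=C/Cc1c(OCOC)c(C)c(CC)oc1=O | intermediate
23 | 4-alkenyl-2-prenyl-3-(triisopropylsilyloxy)cyclobut-2-en-1-one from 22 and 21 (racemic) | O=C1C(CC=C(C)C)=C(O[Si](C(C)C)(C(C)C)C(C)C)C1/C(OC)=C/Cc1c(OCOC)c(C)c(CC)oc1=O | intermediate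
24 | dienylketene from ring opening of 23 | O=C=C(CC=C(C)C)/C(O[Si](C(C)C)(C(C)C)C(C)C)=C\C(OC)=C\Cc1c(OCOC)c(C)c(CC)oc1=O | intermediate
25 | 5-methoxy-2-prenyl-6-(pyronylmethyl)-3-(triisopropylsilyloxy)cyclohexa-2,4-dien-1-one (racemic) | O=C1C(CC=C(C)C)=C(O[Si](C(C)C)(C(C)C)C(C)C)C=C(OC)C1Cc1c(OCOC)c(C)c(CC)oc1=O | intermediate
26 | 6-ethyl-3-{[2-hydroxy-6-methoxy-3-(3-methylbut-2-en-1-yl)-4-(triisopropylsilyloxy)phenyl]methyl}-4-(methoxymethoxy)-5-methyl-2H-pyran-2-one | CCc1oc(=O)c(Cc2c(O)c(CC=C(C)C)c(O[Si](C(C)C)(C(C)C)C(C)C)cc2OC)c(OCOC)c1C | intermediate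
27 | 3-{[2,4-dihydroxy-6-methoxy-3-(3-methylbut-2-en-1-yl)phenyl]methyl}-6-ethyl-4-(methoxymethoxy)-5-methyl-2H-pyran-2-one | CCc1oc(=O)c(Cc2c(O)c(CC=C(C)C)c(O)cc2OC)c(OCOC)c1C | intermediate
28 | 6-ethyl-3-{[6-methoxy-2,4-bis(methoxymethoxy)-3-(3-methylbut-2-en-1-yl)phenyl]methyl}-4-(methoxymethoxy)-5-methyl-2H-pyran-2-one | CCc1oc(=O)c(Cc2c(OCOC)c(CC=C(C)C)c(OCOC)cc2OC)c(OCOC)c1C | intermediate
29 | 6-ethyl-3-{[5-iodo-6-methoxy-2,4-bis(methoxymethoxy)-3-(3-methylbut-2-en-1-yl)phenyl]methyl}-4-(methoxymethoxy)-5-methyl-2H-pyran-2-one | CCc1oc(=O)c(Cc2c(OCOC)c(CC=C(C)C)c(OCOC)c(I)c2OC)c(OCOC)c1C | intermediate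
30 | (2R)-2-methylbutanoic acid | OC(=O)[C@H](C)CC | starting material
31 | (2R)-2-methylbutan-1-ol | OC[C@H](C)CC | intermediate
32 | (2R)-2-methylbutanal | O=C[C@H](C)CC | intermediate
33 | arylmagnesium chloride from 29 (magnesium at C5 of ring A) | CCc1oc(=O)c(Cc2c(OCOC)c(CC=C(C)C)c(OCOC)c([Mg]Cl)c2OC)c(OCOC)c1C | intermediate
34 | 6-ethyl-3-{[5-[(2R)-1-hydroxy-2-methylbutyl]-6-methoxy-2,4-bis(methoxymethoxy)-3-(3-methylbut-2-en-1-yl)phenyl]methyl}-4-(methoxymethoxy)-5-methyl-2H-pyran-2-one (carbinol epimers) | CCc1oc(=O)c(Cc2c(OCOC)c(CC=C(C)C)c(OCOC)c(C(O)[C@H](C)CC)c2OC)c(OCOC)c1C | intermediate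
35 | 6-ethyl-3-{[6-methoxy-2,4-bis(methoxymethoxy)-5-[(2R)-2-methylbutanoyl]-3-(3-methylbut-2-en-1-yl)phenyl]methyl}-4-(methoxymethoxy)-5-methyl-2H-pyran-2-one | CCc1oc(=O)c(Cc2c(OCOC)c(CC=C(C)C)c(OCOC)c(C(=O)[C@H](C)CC)c2OC)c(OCOC)c1C | intermediate
36 | 3-{[2,4-dihydroxy-6-methoxy-5-[(2R)-2-methylbutanoyl]-3-(3-methylbut-2-en-1-yl)phenyl]methyl}-6-ethyl-4-hydroxy-5-methyl-2H-pyran-2-one | CCc1oc(=O)c(Cc2c(O)c(CC=C(C)C)c(O)c(C(=O)[C@H](C)CC)c2OC)c(O)c1C | target

**Step count**

Total: 18 steps. Longest linear sequence: 13 steps (steps 1, 2, 3, 4, 5, 7, 10, 11, 12, 13, 16, 17, 18).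

**Steps most likely to fail, with fallbacks**

1. Step 10. The methoxy-substituted vinylketene may be captured too slowly by the siloxyalkyne, so that it dimerises or acylates the phenol as it forms, and the siloxyalkyne may degrade on long heating. The fallback gives up the benzannulation for the known methylene bridging of a phloroglucinol with a 4-hydroxypyrone; it sets out from 5 and comes back at 28. Commercial 5-methoxybenzene-1,3-diol is protected (MOMCl, i-Pr2NEt) to 1-methoxy-3,5-bis(methoxymethoxy)benzene F1. n-BuLi (THF, 0 °C) metalates the position between the two MOM-oxy groups to give the aryllithium F2, which with CuI (cat.) and prenyl bromide 16 gives 5-methoxy-1,3-bis(methoxymethoxy)-2-(3-methylbut-2-en-1-yl)benzene F3. HCl/MeOH at rt frees 5-methoxy-2-(3-methylbut-2-en-1-yl)benzene-1,3-diol F4, whose two open ring positions are equivalent. Separately, 5 and dimethylmethylideneammonium iodide give the Mannich base 3-[(dimethylamino)methyl]-6-ethyl-4-hydroxy-5-methyl-2H-pyran-2-one F5. Heated with F4 (MeCN, 70 °C), F5 loses dimethylamine to the 3-methylidene-pyran-2,4-dione F6, which alkylates F4 next to a phenol OH to give the methylene-bridged triol F7. MOMCl/i-Pr2NEt (excess) then converts F7 into 28.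

2. Step 7. The aldoketene may oligomerise before it meets the volatile alkyne, and the acid chloride may lose its MOM group if the pyrone C4 oxygen attacks the acyl carbon. The fallback swaps the alkyne for a ketene acetal; it sets out from 9 and comes back at 15 or, by a second branch, at 27. Ketene 14, generated as in step 7 (acid chloride added slowly so that dehydrochlorination outruns direct C-acylation of the acetal), is trapped by commercial, non-volatile and more nucleophilic 1,1-dimethoxyethene to give 2-{[6-ethyl-4-(methoxymethoxy)-5-methyl-2-oxo-2H-pyran-3-yl]methyl}-3,3-dimethoxycyclobutan-1-one F8. Loss of methanol (Et3N, or silica gel) can occur towards the ring CH2, which gives 15, or towards the substituted carbon, which gives the 2-substituted 3-methoxycyclobut-2-en-1-one F9. F9 is still usable: heated with 21 as in step 10 it should pass through vinylketene F10, alkenylcyclobutenone F11, dienylketene F12 and cyclohexadienone F13 to the regioisomeric silyl phenol F14. F14 has the same ring A carbon and oxygen pattern with the silyl group on the C2 oxygen and the free OH at C4, and Bu4NF/AcOH converts it into 27.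

3. Step 3. C-alkylation of the weakly nucleophilic pyronate by the acrylate may be slow, so that reversible O-addition or a second alkylation at C3 takes over. The fallback uses an organocatalytic reductive alkylation; it sets out from 5 and comes back at 9. Pyrone 5, commercial 3-(benzyloxy)propanal, Hantzsch ester and L-proline (cat., CH2Cl2, rt) give the Knoevenagel alkylidene F15, which is reduced in the flask by hydride transfer to 3-[3-(benzyloxy)propyl]-6-ethyl-4-hydroxy-5-methyl-2H-pyran-2-one F16. MOMCl/i-Pr2NEt gives the MOM ether F17, hydrogenolysis (H2, Pd/C, EtOAc) gives the primary alcohol F18, and TEMPO (cat.)/PhI(OAc)2 in MeCN/H2O oxidises F18 to acid 9.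

**Further compounds**

F1 | step 10 | 1-methoxy-3,5-bis(methoxymethoxy)benzene | COCOc1cc(OC)cc(OCOC)c1
F2 | step 10 | [4-methoxy-2,6-bis(methoxymethoxy)phenyl]lithium | COCOc1cc(OC)cc(OCOC)c1[Li]
F3 | step 10 | 5-methoxy-1,3-bis(methoxymethoxy)-2-(3-methylbut-2-en-1-yl)benzene | COCOc1cc(OC)cc(OCOC)c1CC=C(C)C
F4 | step 10 | 5-methoxy-2-(3-methylbut-2-en-1-yl)benzene-1,3-diol | COc1cc(O)c(CC=C(C)C)c(O)c1
F5 | step 10 | 3-[(dimethylamino)methyl]-6-ethyl-4-hydroxy-5-methyl-2H-pyran-2-one | CCc1oc(=O)c(CN(C)C)c(O)c1C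
F6 | step 10 | 6-ethyl-5-methyl-3-methylidene-2H-pyran-2,4(3H)-dione | CCC1=C(C)C(=O)C(=C)C(=O)O1
F7 | step 10 | 3-{[2,4-dihydroxy-6-methoxy-3-(3-methylbut-2-en-1-yl)phenyl]methyl}-6-ethyl-4-hydroxy-5-methyl-2H-pyran-2-one | CCc1oc(=O)c(Cc2c(O)c(CC=C(C)C)c(O)cc2OC)c(O)c1C
F8 | step 7 | 2-{[6-ethyl-4-(methoxymethoxy)-5-methyl-2-oxo-2H-pyran-3-yl]methyl}-3,3-dimethoxycyclobutan-1-one (racemic) | COC1(OC)CC(=O)C1Cc1c(OCOC)c(C)c(CC)oc1=O
F9 | step 7 | 2-{[6-ethyl-4-(methoxymethoxy)-5-methyl-2-oxo-2H-pyran-3-yl]methyl}-3-methoxycyclobut-2-en-1-one | COC1=C(Cc2c(OCOC)c(C)c(CC)oc2=O)C(=O)C1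
F10 | step 7 | 3-methoxy-2-{[6-ethyl-4-(methoxymethoxy)-5-methyl-2-oxo-2H-pyran-3-yl]methyl}buta-1,3-dien-1-one (vinylketene) | O=C=C(Cc1c(OCOC)c(C)c(CC)oc1=O)C(OC)=C
F11 | step 7 | 4-(1-methoxyethenyl)-2-prenyl-4-(pyronylmethyl)-3-(triisopropylsilyloxy)cyclobut-2-en-1-one (racemic) | O=C1C(CC=C(C)C)=C(O[Si](C(C)C)(C(C)C)C(C)C)C1(Cc1c(OCOC)c(C)c(CC)oc1=O)C(OC)=C
F12 | step 7 | dienylketene from ring opening of F11 | O=C=C(CC=C(C)C)C(O[Si](C(C)C)(C(C)C)C(C)C)=C(Cc1c(OCOC)c(C)c(CC)oc1=O)C(OC)=C
F13 | step 7 | 5-methoxy-2-prenyl-4-(pyronylmethyl)-3-(triisopropylsilyloxy)cyclohexa-2,4-dien-1-one | O=C1C(CC=C(C)C)=C(O[Si](C(C)C)(C(C)C)C(C)C)C(Cc2c(OCOC)c(C)c(CC)oc2=O)=C(OC)C1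
F14 | step 7 | 6-ethyl-3-{[4-hydroxy-6-methoxy-3-(3-methylbut-2-en-1-yl)-2-(triisopropylsilyloxy)phenyl]methyl}-4-(methoxymethoxy)-5-methyl-2H-pyran-2-one | CCc1oc(=O)c(Cc2c(O[Si](C(C)C)(C(C)C)C(C)C)c(CC=C(C)C)c(O)cc2OC)c(OCOC)c1C
F15 | step 3 | 3-[3-(benzyloxy)propylidene]-6-ethyl-5-methyl-2H-pyran-2,4(3H)-dione | CCC1=C(C)C(=O)C(=CCCOCc2ccccc2)C(=O)O1
F16 | step 3 | 3-[3-(benzyloxy)propyl]-6-ethyl-4-hydroxy-5-methyl-2H-pyran-2-one | CCc1oc(=O)c(CCCOCc2ccccc2)c(O)c1C
F17 | step 3 | 3-[3-(benzyloxy)propyl]-6-ethyl-4-(methoxymethoxy)-5-methyl-2H-pyran-2-one | CCc1oc(=O)c(CCCOCc2ccccc2)c(OCOC)c1C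
F18 | step 3 | 6-ethyl-3-(3-hydroxypropyl)-4-(methoxymethoxy)-5-methyl-2H-pyran-2-one | CCc1oc(=O)c(CCCO)c(OCOC)c1C
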